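Count time here in lifetimes of the reagent being fed, not in minutes.

all flasks: time 2.0 min
- Friday's: starting complex 1.0 mM (fed, over 1.5 min); incoming ligand 1.10 mM; all else is in the flask from the start; the feed brings no volume worth counting
- Sunday's: starting complex 1.0 mM; incoming ligand 1.10 mM (fed, over 1.5 min); all else is in the flask from the start; the feed brings no volume worth counting
- Tuesday's: starting complex 1.0 mM; incoming ligand 1.10 mM (in portions, 2, over 1.5 min); first portion at the start, last at 1.5 min
- Wednesday's: starting complex 1.0 mM; incoming ligand 1.10 mM; everything together at the start

- the flask that comes out highest in share of complex with two exchanged in complex with two exchanged plus complex with three exchanged, or "all alike" when all lie within 1.5 percentage points (Friday's / Sunday's / Tuesday's / Wednesday's / all alike)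
- share of complex with two exchanged in complex with two exchanged plus complex with three exchanged at the end, Friday's
- share of complex with two exchanged in complex with two exchanged plus complex with three exchanged at the end, Sunday's
- share of complex with two exchanged in complex with two exchanged plus complex with three exchanged at the end, Tuesday's
- share of complex with two exchanged in complex with two exchanged plus complex with three exchanged at the end, Wednesday's

Ligand goes onto the starting complex, then onto each product in turn, and leaving ligand slowly takes the complex with two exchanged off to side product.

Two extremes can be solved in your head. Put ligand into a great excess of starting complex, and each ligand meets starting complex first, so the share tends to the whole. Drip complex into a standing excess of ligand, and each complex runs through to three exchanged, so the share tends to nothing while that excess lasts.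

To place the real flasks between these, take the pseudo-first-order lifetime of starting complex against the charged ligand, 0.316 min. Dividing 1.5 min by it gives 4.75: this is the feed number, the feed time counted in those lifetimes. The crossing stands at one. Far below it a flask fed with starting complex behaves like a batch.

Friday's stands above the crossing, so I put it toward the second extreme, under 50.0%. Sunday's feed number, taken against everything charged, is 4.3, but it does not place that flask. The steps that use ligand are each first order in it, so feeding it changes their pace together and leaves their ratio. So I put Sunday's level with Wednesday's, the batch, apart from the leak to side product. Tuesday's portions are beyond this number, and so is the leak to side product.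

The forecast chose Tuesday's, with 40%, 60%, 67% and 50% for Friday's, Sunday's, Tuesday's and Wednesday's, reasoning that “Tuesday's late second portion comes out best because it makes much of that complex shortly before the end”.

    complex with one exchanged + incoming ligand → leaving ligand + complex with two exchanged (k1 = 150 M⁻¹ s⁻¹)
    leaving ligand + complex with two exchanged → side product (k2 = 11 M⁻¹ s⁻¹)
    complex with two exchanged + incoming ligand → leaving ligand + complex with three exchanged (k3 = 47 M⁻¹ s⁻¹)
    starting complex + incoming ligand → leaving ligand + complex with one exchanged (k4 = 48 M⁻¹ s⁻¹)

The flasks give 41.4% for Friday's, 66.0% for Sunday's, 71.0% for Tuesday's and 50.8% for Wednesday's, so Tuesday's stands highest and my bound on Friday's holds. Sunday's stands 15 percentage points above Wednesday's, and its side product is 11.4% against 19.5% for Wednesday's. Friday's fed over 0.450 min gives 48.7%, higher than with its usual feed. Its feed number there is 1.42, near the crossing, and its share lies near Wednesday's.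

Now take Friday's with 1.9 mM of ligand. The feed number rises to 8.21, above Friday's, which points to a lower share. That flask gives 23.2%, lower than Friday's.

(The numbers of this flask stand for no real mixture; the result is computed.)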